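(All runs come from a simulation from invented constants; noise was put on by code.)

No constant is given, so the constants have to be read from the earlier runs, with every amount taken as a fraction of the Z charged.

| flask | Z | E | G | temperature | remark | time |
|---|---|---|---|---|---|---|
| birch | 0.26 M | 1.5 equiv | 2 equiv | 85 °C | run made earlier |  |
| cedar | 0.26 M | 1.5 equiv | 2.8 equiv | 100 °C | run made earlier |  |
| larch | 0.26 M | 1.5 equiv | 4.4 equiv | 85 °C | run made earlier |  |
| oak | 0.39 M | 1.5 equiv | 2 equiv | 100 °C | run made earlier |  |
| green | 0.26 M | 1.50 equiv | 2.00 equiv |  | everything together at the start at 70 °C, warmed to 100 °C at 40 min | 50 min |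
| amber | 0.26 M | 1.50 equiv (fed, over 40 min) | 2.00 equiv | 100 °C | all else is in the flask from the start; the feed brings no volume worth counting | 50 min |
| red | 0.26 M (fed, over 40 min) | 1.50 equiv | 2.00 equiv | 100 °C | all else is in the flask from the start; the feed brings no volume worth counting | 50 min |
| teal | 0.26 M (fed, over 40 min) | 1.50 equiv | 2.00 equiv |  | the addition at 70 °C, then warmed to 100 °C; the feed brings no volume worth counting | 50 min |
| ochre | 0.26 M | 1.50 equiv | 2.00 equiv | 100 °C | everything together at the start | 50 min |

- birch (time / min: D / %, L / %): 8.00: 14.6, 6.9; 25.0: 34.6, 12.7; 50.0: 49.5, 14.5; 80.0: 60.0, 15.0; 120: 68.3, 14.6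
- cedar (time / min: D / %, L / %): 5.00: 22.8, 12.4; 15.0: 44.4, 17.2; 30.0: 60.2, 17.1; 40.0: 66.4, 17.2; 60.0: 71.9, 18.0
- larch (time / min: D / %, L / %): 10.0: 17.5, 13.8; 20.0: 26.6, 20.8; 30.0: 33.7, 25.1; 60.0: 45.2, 29.0; 120: 54.2, 30.6
- oak (time / min: D / %, L / %): 5.00: 31.4, 11.3; 10.0: 45.6, 16.1; 15.0: 54.9, 15.6; 30.0: 67.6, 16.4; 60.0: 78.0, 16.3

(readings scatter by 0.5 percentage points)

- the numbers in the tables scatter by 0.5 percentage points (one standard deviation)

1. which flask leads in share of D in D plus L ("all alike" within 1.5 percentage points) (green / amber / red / teal / ochre / all alike)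
2. share of D in D plus L at the end, green
3. share of D in D plus L at the end, amber
4. share of D in D plus L at the end, red
5. share of D in D plus L at the end, teal
6. share of D in D plus L at the end, ochre

With just the main step, Z + E to D, the share of D in D plus L is 100 %. Adding Z + G to L lowers that share. The last L in larch over that in birch is 2.10 for a ratio of G of 2.20, so L follows G. Yet in cedar the readings of L stay near 17.4% from 15.0 min on, while D climbs from 44.4% to 71.9%. So a third process is added: G is lost without Z, taken here as first order.

G is not read, but if L forms at a rate proportional to Z times G, and Z and G are both taken to fall first order, the burst fades at the sum of their loss rates. In cedar, 12.4% of L stands at 5.00 min, which gives a fading rate of 0.250 min⁻¹. Z, taken as what D and L have not used, falls in cedar at 0.0868 min⁻¹ over the same time. The difference leaves G in cedar a mean life of 6.12 min, a value that carries the scatter of the readings.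

Now Z is fed over 40 min, longer than this life. If Z drains at the same first-order rate in both modes, integrating Z times G gives L fed over L batch as mean life over feed time, 0.153. This survival ratio is an inverse Damköhler number. Scaling cedar to 2.00 equiv of G puts L in ochre at 12.4%, so this reckoning puts L in red at 1.90%. It gives L, not the share, and it gives no number for green and teal, which begin at 70 °C, below the temperatures of the earlier runs.

The forecast names red as leader, with shares of 75% for green, 80% for amber, 95% for red, 77% for teal and 85% for ochre. Its grounds include this: “Trapping is favoured by high Z and low temperature”.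

The flasks give 76.6% for green, 78.4% for amber, 96.5% for red, 78.5% for teal and 84.9% for ochre, so red leads.

    Z + E → D (k = 0.00274 L mol⁻¹ s⁻¹, Ea = 77.0 kJ mol⁻¹)
    Z + G → L (k = 9.39 × 10⁻⁴ L mol⁻¹ s⁻¹, Ea = 87.0 kJ mol⁻¹)
    G + D → Q (k = 3.99 × 10⁻⁴ L mol⁻¹ s⁻¹, Ea = 89.0 kJ mol⁻¹)
    G → J (k = 0.00231 s⁻¹, Ea = 115 kJ mol⁻¹)
    (constants at 100 °C)

The path from G to J has the largest single effect on the gap between red and green: taken away, that gap goes from 20 percentage points to −6.1 points. Red ends with 2.46% of L and ochre with 13.1%, a ratio of 0.188 against the survival ratio of 0.153. A neighbour flask, the same as red but with 5.00 equiv of G, comes by the survival ratio to 4.75% of L, and at 50.0 min it holds 5.80%, with a share of 91.8%.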